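(Its constants are those of an exercise; what happens was integrated by code.)

Take the four flasks below and count, for each hand of the substrate, how many lifetimes it has lived by the end.

the same everywhere: D 0.012 M; L 0.0480 M; Z 0.012 M; time 2.0 d
- cedar: temperature 30 °C
- larch: temperature 50 °C
- maple: temperature 70 °C
- alder: temperature 10 °C

    L + D → L.D (k1 = 13.3 L mol⁻¹ h⁻¹, Ea1 = 61.0 kJ mol⁻¹)
    L + Z → L.Z (k2 = 6.61 L mol⁻¹ h⁻¹, Ea2 = 63.0 kJ mol⁻¹)
    D ⇌ Z (k3 = 0.00319 h⁻¹, Ea3 = 127 kJ mol⁻¹)
    2 L → L2 (k4 = 1.27 L mol⁻¹ h⁻¹, Ea4 = 73.0 kJ mol⁻¹)
    L → J (k5 = 6.02 × 10⁻⁵ h⁻¹, Ea5 = 128 kJ mol⁻¹)
    L → Q (k6 = 0.00774 h⁻¹, Ea6 = 120 kJ mol⁻¹)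
    (constants at 50 °C)

- L is single-handed; D and Z are mirror images of each other, charged as a racemate, each of them at the stated concentration
- a step written with two of one species runs at k times the square of its concentration and takes two of it each time
- at 50 °C the constants are as listed, elsewhere as the activation energies make them
- an excess is the difference of the two amounts in percent of their sum
- an excess is below zero if the other one leads
- the handed part of L does not stay in what it makes, so the products of the two hands are mirror images too

- the best flask by excess of L.D over L.Z; "all alike" if 1.5 percentage points covers them all (cedar / larch / maple / alder / all alike)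
- excess of L.D over L.Z at the end, cedar
- excess of L.D over L.Z at the end, larch
- excess of L.D over L.Z at the end, maple
- excess of L.D over L.Z at the end, alder

What do you count? L is the same for D and Z, so each hand's lifetimes grow with its rate constant times cL, summed over time. At one temperature, whatever happens to cL, the ratio of the two counts stays the rate-constant ratio. Call this the selectivity factor s, the lifetimes D lives for each one Z lives.

And in alder? At 10 °C the activation energies make the constants 0.538 L mol⁻¹ h⁻¹ for D and 0.241 L mol⁻¹ h⁻¹ for Z, so s is 2.24.

Does D ⇌ Z not spoil the count? Not in alder, because its relaxation half-life by that step alone, 3600 d, is far longer than the 2.0 d of the run. In maple that half-life is 6.91 h, shorter than the run, so in maple what is left of each hand can no longer be read from its count, and I reckon alder and no further.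

How many lifetimes does D live in alder? With cL held at its charge, 1.24.

But cL does not stay at its charge, does it? No. In alder that count, together with the step joining two L at its starting rate, would take 0.0197 M of L. Both parts are overstated, but they give alder an estimated mean cL of 0.0382 M. The count for D in alder then falls to 0.986.

What is left, then? In alder I reckon D left at 37.3% and Z left at 64.3%, each of its own charge. In alder I take each product as what its hand has lost, so my excess of L.D over L.Z in alder is 27.5%.

The forecast names alder as best, with 9.9% for cedar, 3.9% for larch and 9.5% for maple. For alder it gives 27.3%, within 25.5% to 29%, on the ground that “at 10 °C it stops at about half conversion and keeps the largest excess”. My own figure of 27.5% for alder is a little higher than that.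

The simulation gives alder as best, with 9.96% for cedar, 3.82% for larch, 9.42% for maple and 27.4% for alder.

In alder, Z left at the end reads 64%, and raised to the power s it gives D left as 36.8%, where the flask reads 37%. The neighbouring flask is alder charged with 0.082 M of L. Its Z left reads 47%, so the same power gives D left as 18.5% and an excess of 21.2%. That neighbouring flask reads D left 19% and excess 21.2%.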